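Rather than hunt a constant for each step, lump them. Call everything not yet target, substrate plus isomer of the product, the pool, and follow the first-order fall of the pool above a floor. This is a pseudo-first-order constant, which I take as linear in [catalyst].

| flask | substrate | catalyst | remark | time |
|---|---|---|---|---|
| theta | 2.9 M (fed, over 2.0 min) | 6.4 mM | run made earlier; the fed solution adds 0.10 times the starting volume |  |
| beta | 2.9 M (fed, over 2.0 min) | 17 mM | run made earlier; the fed solution adds 0.10 times the starting volume |  |
| Wednesday's | 2.9 M | 25 mM | everything together at the start, the whole solution of substrate included, so that from the start the volume is larger by 0.10 times the starting volume | 15 min |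
| Saturday's | 2.9 M (fed, over 2.0 min) | 8.4 mM | the fed solution adds 0.10 times the starting volume | 15 min |

| run | time / min | target / % | isomer of the product / % |
|---|---|---|---|
| theta | 0.667 | 7 | 8 |
| theta | 1.00 | 5 | 16 |
| theta | 1.33 | 12 | 26 |
| theta | 2.00 | 10 | 37 |
| theta | 3.00 | 30 | 41 |
| theta | 5.00 | 41 | 31 |
| theta | 8.00 | 60 | 20 |
| beta | 1.00 | 7 | 17 |
| beta | 2.00 | 19 | 39 |
| beta | 3.00 | 31 | 39 |
| beta | 4.00 | 44 | 34 |
| beta | 5.00 | 52 | 27 |
| beta | 6.00 | 57 | 23 |
| beta | 8.00 | 72 | 17 |

(readings scatter by 2 percentage points)

- every charge counts on the volume at the start, and the solution that is fed holds the whole dose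
- the numbers in the tables scatter with a standard deviation of 2 percentage points
- what may be going on: substrate <-> target; target + catalyst <-> isomer of the product + catalyst; isomer of the product <-> substrate
- percentages count the whole charge, also what has not yet gone in

1. which one finishes higher in share of target in all that became target or isomer of the product ("neither" within 2 percentage points) (Wednesday's / Saturday's / neither)
2. share of target in all that became target or isomer of the product, Wednesday's
3. share of target in all that became target or isomer of the product, Saturday's

Round one sets the floor at zero. The readings between 3.00 min and 8.00 min put the fall of the theta pool at 0.112 min⁻¹ and that of the beta pool at 0.180 min⁻¹. For Saturday's I borrow the theta pool read at 3.00 min as a starting point, although the two differ in catalyst, 8.4 mM against 6.4 mM; for Wednesday's I start from the whole charge at the start. Scaling the constants gives an estimated pool of 15.6 % for Saturday's and 3.08 % for Wednesday's. The last readings of theta and beta put isomer of the product at 0.554 of the pool on average, and with that fraction the estimated shares are 90.7 % for Saturday's and 98.3 % for Wednesday's.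

The weak link is the zero floor. Three evenly spaced theta pools give a floor of 9.92 %, but the beta ones give −2.77 %. The scatter leaves it open, and I keep the theta value. Put back, it raises the constants read from the runs to 0.138 min⁻¹ for theta and 0.237 min⁻¹ for beta. For Saturday's this gives 0.157 min⁻¹, the pool constant, and for Wednesday's 0.311 min⁻¹. The estimated pools become 19.1 % for Saturday's and 10.8 % for Wednesday's. I commit to 88.5 % for Saturday's and 93.7 % for Wednesday's, which finishes higher.

The forecast says Wednesday's, 92 % against 88 %: “Substrate is available from the start”.

The flasks give Wednesday's, with 92.1 % for Wednesday's and 87.6 % for Saturday's.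

    substrate ⇌ target (K = 18.0, k = 0.00420 s⁻¹)
    target + catalyst ⇌ isomer of the product + catalyst, rate k2*[catalyst]*[target] forward; the back reaction follows from the equilibrium constant (K = 0.0720, k = 0.0110 L mol⁻¹ s⁻¹)
    isomer of the product ⇌ substrate (k = 0.0210 s⁻¹)

Now use the pool constant 0.157 min⁻¹ on the neighbour, Saturday's recipe read at 10 min. Starting again from the theta pool at 3.00 min and the same floor, I reckon the pool at 29.9 %. That estimate means target 70.1 %, isomer of the product 16.6 % and a share of 80.9 %. The neighbour flask holds 69.4 % of target and 17.6 % of isomer of the product, a share of 79.7 %.

(The runs are simulated with made-up constants.)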